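**Plan**

- Retrosynthesis cuts, in order: the two pyrrole-carbonyl–N amide bonds, the two imidazole C2–NH2 bonds, the two exocyclic CH2–N bonds and, as the central cut, the two cyclobutane–imidazole C–C bonds. This leads back to a trans-cyclobutane-1,2-dicarboxylic acid, 4-iodoimidazole and two 2-(trichloroacetyl)pyrroles.
- Enabling feature: with the ring labelled Ca(imidazole)–Cb(CH2N)–Cc(CH2N)–Cd(imidazole), the bond from Ca to imidazole C5 lies β to the exocyclic carbon on Cb, and the bond from Cd to imidazole C5 lies β to the exocyclic carbon on Cc. At the carboxamide oxidation level each arm is therefore a directing group for its one neighbouring ring CH2.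
- Forward order: no ring is built (cyclobutane, imidazoles and pyrroles are bought). The sequence is bis(quinolin-8-ylamide), twofold C–H heteroarylation, amide-to-aldehyde reduction with epimerisation, reductive amination, C2 azidation, global hydrogenation, desulfamoylation, then two successive N-acylations.
- Stereochemistry: Cb and Cc come from the (1R,2R)-diacid. Ca and Cd are set by cis delivery from the chelating amides. Cb and Cc are then inverted by base at the aldehyde stage to the all-trans array, with the non-acidic Ca and Cd as fixed anchors.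
- The C2 symmetry of the core is kept until the penultimate step, where one of two homotopic aminomethyl groups is acylated.

Key step: step 3

Assumption: the (1R,2R)-diacid 1 is bought as the single enantiomer (it is also accessible by classical resolution of the racemic trans-diacid), and the imidazol-5-yl positions of the target SMILES are treated as the 4(5)-tautomers.

Locants used in the names: C1 and C2 of the cyclobutane carry the one-carbon arms (Cc, Cb); C3 and C4 carry the imidazoles (Ca, Cd).

**Route**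

Step 1
Reactants: 1 (1R,2R)-cyclobutane-1,2-dicarboxylic acid; 2 8-aminoquinoline (two equivalents incorporated)
Product: 4 (1R,2R)-N1,N2-di(quinolin-8-yl)cyclobutane-1,2-dicarboxamide, via diacid chloride 3 (not isolated)
Conditions: (COCl)2 (2.5 equiv), cat. DMF, CH2Cl2, 0 °C to rt; evaporate; then 2 (2.2 equiv), pyridine, cat. DMAP, CH2Cl2, 0 °C to rt
Reagents that add atoms: oxalyl chloride (two equivalents), ClC(=O)C(=O)Cl (supplies the two chlorine atoms of 3; none of its atoms remain in 4)
Why: Acid chloride formation at both carboxyl groups followed by twofold N-acylation of the weakly nucleophilic aminoquinoline is the standard way to install this auxiliary; pyridine instead of a trialkylamine limits ketene formation, so Cb and Cc should keep their configuration.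

Step 2
Reactants: 5 4-iodo-1H-imidazole
Product: 6 4-iodo-N,N-dimethyl-1H-imidazole-1-sulfonamide
Conditions: Me2NSO2Cl, Et3N, CH2Cl2, rt
Reagents that add atoms: dimethylsulfamoyl chloride, CN(C)S(=O)(=O)Cl
Why: N-Sulfonylation of the imidazole should occur at the nitrogen remote from iodine (the less hindered, thermodynamically preferred 1,4-isomer), and the sulfamoyl group lowers the basicity of N3 for the palladium step and later directs C2 lithiation.

Step 3
Reactants: 4 (1R,2R)-N1,N2-di(quinolin-8-yl)cyclobutane-1,2-dicarboxamide; 6 4-iodo-N,N-dimethyl-1H-imidazole-1-sulfonamide (two equivalents incorporated)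
Product: 8 (1R,2R,3R,4R)-3,4-bis[1-(dimethylsulfamoyl)-1H-imidazol-4-yl]-N1,N2-di(quinolin-8-yl)cyclobutane-1,2-dicarboxamide, via mono-imidazolyl bisamide 7 (not isolated)
Conditions: 6 (4 equiv), Pd(OAc)2 (20 mol %), AgOAc (4 equiv), PivOH (1 equiv), t-AmOH, 100 °C, sealed tube
Reagents that add atoms: none
Why: Each deprotonated quinolinylamide binds divalent palladium as an N,N-chelate, and carboxylate-assisted concerted metalation-deprotonation of the cis β-methylene hydrogen gives a five-membered palladacycle; oxidative addition of 6 to tetravalent palladium, C–C reductive elimination and iodide removal by AgOAc then turn the cycle over, first to 7 and then to 8. The closest known reaction type is the 8-aminoquinoline-directed palladium-catalysed β-C(sp3)–H arylation of cyclobutanecarboxamides with aryl and heteroaryl iodides. No ring is closed; two C–C bonds (Ca–imidazole and Cd–imidazole) and two stereocentres are formed. Ca and Cd are controlled by Cb and Cc, because the palladacycle can form only on the ring face carrying the directing amide, so each imidazole should arrive cis to its neighbouring amide and, the amides being trans, trans to the other imidazole. The step needs methylene over methine selectivity (each amide also has a cis β-methine hydrogen on the other amide-bearing carbon), which the strong preference of this metalation for secondary over tertiary C–H bonds secures, and each amide has exactly one β-methylene, so no regioisomer is possible. Excess iodide drives 7 on to 8, and the electron-poor N-sulfamoyl imidazole should bind the catalyst only weakly through N3.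

Step 4
Reactants: 8 (1R,2R,3R,4R)-3,4-bis[1-(dimethylsulfamoyl)-1H-imidazol-4-yl]-N1,N2-di(quinolin-8-yl)cyclobutane-1,2-dicarboxamide
Product: 11 (1S,2S,3R,4R)-3,4-bis[1-(dimethylsulfamoyl)-1H-imidazol-4-yl]cyclobutane-1,2-dicarbaldehyde (all-trans), via bis(quinolinyl aldimine) 9 (not isolated), via cis-configured dialdehyde 10 (not isolated)
Conditions: Cp2Zr(H)Cl (6 equiv), THF, rt; 1 M aq. HCl, 0 °C; crude 10, DBU (0.5 equiv), CH2Cl2, rt
Reagents that add atoms: water (two equivalents), O (supplies the two aldehyde oxygens on hydrolysis of 9)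
Why: Cp2Zr(H)Cl deprotonates each secondary amide and reduces the zirconium amidate to the N-aryl aldimine with loss of the oxygen to zirconium (the known reduction of secondary amides, including quinolin-8-ylamides on cyclobutanes, to imines and aldehydes); cold aqueous acid hydrolyses 9 and removes the aminoquinoline, and DBU then equilibrates the two α-formyl centres Cb and Cc through their enols to the all-trans isomer, the thermodynamic minimum, while the non-acidic Ca and Cd stay fixed.

Step 5
Reactants: 11 (1S,2S,3R,4R)-3,4-bis[1-(dimethylsulfamoyl)-1H-imidazol-4-yl]cyclobutane-1,2-dicarbaldehyde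
Product: 12 (1R,2R,3S,4S)-1,2-bis[(dibenzylamino)methyl]-3,4-bis[1-(dimethylsulfamoyl)-1H-imidazol-4-yl]cyclobutane
Conditions: Bn2NH (2.5 equiv), NaBH(OAc)3 (3 equiv), cat. AcOH, ClCH2CH2Cl, rt
Reagents that add atoms: dibenzylamine (two equivalents incorporated), C(NCc1ccccc1)c1ccccc1
Why: Twofold reductive amination, in which the iminium ions from the α-branched aldehydes are reduced faster than the aldehydes themselves; any enamine-mediated epimerisation is harmless because 11 is already the thermodynamic isomer, and the tertiary dibenzylamines carry no N–H, which the next step requires.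

Step 6
Reactants: 12 (1R,2R,3S,4S)-1,2-bis[(dibenzylamino)methyl]-3,4-bis[1-(dimethylsulfamoyl)-1H-imidazol-4-yl]cyclobutane
Product: 14 (1R,2R,3S,4S)-1,2-bis[(dibenzylamino)methyl]-3,4-bis[2-azido-1-(dimethylsulfamoyl)-1H-imidazol-4-yl]cyclobutane, via bis(2-lithioimidazole) 13 (not isolated)
Conditions: n-BuLi (2.4 equiv), THF, −78 °C; TsN3 (2.6 equiv), −78 to 0 °C; aq. NH4Cl
Reagents that add atoms: n-butyllithium (two equivalents), [Li]CCCC (the two lithium atoms of 13); tosyl azide (two equivalents), Cc1ccc(cc1)S(=O)(=O)N=[N+]=[N-] (the azide nitrogens of 14)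
Why: Directed lithiation and electrophilic azidation, in which the C2–H between the two ring nitrogens, acidified by the N1-sulfamoyl group, is removed selectively and the 2-lithioimidazole adds to the sulfonyl azide to give a triazenyl anion that fragments to the heteroaryl azide and sulfinate; the stereocentres are not acidic under these conditions.

Step 7
Reactants: 14 (1R,2R,3S,4S)-1,2-bis[(dibenzylamino)methyl]-3,4-bis[2-azido-1-(dimethylsulfamoyl)-1H-imidazol-4-yl]cyclobutane
Product: 15 (1R,2R,3S,4S)-1,2-bis(aminomethyl)-3,4-bis[2-amino-1-(dimethylsulfamoyl)-1H-imidazol-4-yl]cyclobutane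
Conditions: H2 (4 atm), Pd(OH)2/C, MeOH–AcOH, rt; basic work-up
Reagents that add atoms: none
Why: Catalytic hydrogenation reduces both heteroaryl azides to amines with loss of dinitrogen and hydrogenolyses the four N-benzyl groups in the same operation, while the sulfamoyl groups, the cyclobutane and its four stereocentres are inert.

Step 8
Reactants: 15 (1R,2R,3S,4S)-1,2-bis(aminomethyl)-3,4-bis[2-amino-1-(dimethylsulfamoyl)-1H-imidazol-4-yl]cyclobutane
Product: 16 (1R,2R,3S,4S)-1,2-bis(aminomethyl)-3,4-bis(2-amino-1H-imidazol-5-yl)cyclobutane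
Conditions: 2 M HCl, MeOH–H2O, 65 °C; then hydroxide-form anion-exchange resin (free base)
Reagents that add atoms: none
Why: Acid hydrolysis of the N-sulfamoyl azole, in which the protonated 2-aminoimidazole is a good leaving group at sulfur; it is placed here because the substrate has no acid-sensitive group yet, so the pyrrole amides and the bromopyrrole never see hot acid.

Step 9
Reactants: 16 (1R,2R,3S,4S)-1,2-bis(aminomethyl)-3,4-bis(2-amino-1H-imidazol-5-yl)cyclobutane; 17 1-(4-bromo-1H-pyrrol-2-yl)-2,2,2-trichloroethanone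
Product: 18 N-{[(1R,2R,3S,4S)-2-(aminomethyl)-3,4-bis(2-amino-1H-imidazol-5-yl)cyclobutyl]methyl}-4-bromo-1H-pyrrole-2-carboxamide
Conditions: 17 (0.8 equiv, slow addition), i-Pr2NEt, DMF, 0 °C to rt; reverse-phase chromatography, recovered 16 recycled
Reagents that add atoms: none
Why: Haloform-type acyl transfer, in which the primary alkylamine adds to the trichloromethyl ketone and expels trichloromethanide as chloroform, far faster than the guanidine-like 2-aminoimidazoles react (the selectivity used for the final amide bond of oroidin-type alkaloids); the two aminomethyl arms are homotopic, so either gives the same product and mono-acylation should be controlled only by the substoichiometric, slowly added donor.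

Step 10
Reactants: 18 N-{[(1R,2R,3S,4S)-2-(aminomethyl)-3,4-bis(2-amino-1H-imidazol-5-yl)cyclobutyl]methyl}-4-bromo-1H-pyrrole-2-carboxamide; 19 2,2,2-trichloro-1-(1H-pyrrol-2-yl)ethanone
Product: 20 desbromosceptrine, N-{[(1R,2R,3S,4S)-3,4-bis(2-amino-1H-imidazol-5-yl)-2-{[(1H-pyrrole-2-carbonyl)amino]methyl}cyclobutyl]methyl}-4-bromo-1H-pyrrole-2-carboxamide
Conditions: 19 (1.2 equiv), i-Pr2NEt, DMF, rt
Reagents that add atoms: none
Why: The same haloform-type acyl transfer to the one remaining primary alkylamine should complete the unsymmetrical bisamide under mild, neutral-to-basic conditions that leave the bromopyrrole, the 2-aminoimidazoles and all four stereocentres untouched.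

**Compound list**

1 | (1R,2R)-cyclobutane-1,2-dicarboxylic acid | C1[C@@H](C(=O)O)[C@H](C(=O)O)C1 | starting material
2 | 8-aminoquinoline | Nc1cccc2cccnc12 | starting material
3 | (1R,2R)-cyclobutane-1,2-dicarbonyl dichloride | C1[C@@H](C(=O)Cl)[C@H](C(=O)Cl)C1 | intermediate (not isolated)
4 | (1R,2R)-N1,N2-di(quinolin-8-yl)cyclobutane-1,2-dicarboxamide | C1[C@@H](C(=O)Nc2cccc3cccnc23)[C@H](C(=O)Nc2cccc3cccnc23)C1 | intermediate
5 | 4-iodo-1H-imidazole | Ic1c[nH]cn1 | starting material
6 | 4-iodo-N,N-dimethyl-1H-imidazole-1-sulfonamide | CN(C)S(=O)(=O)n1cnc(I)c1 | intermediate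
7 | (1R,2R,3R)-3-[1-(dimethylsulfamoyl)-1H-imidazol-4-yl]-N1,N2-di(quinolin-8-yl)cyclobutane-1,2-dicarboxamide (imidazole cis to the adjacent amide) | CN(C)S(=O)(=O)n1cnc(c1)[C@H]2[C@@H](C(=O)Nc3cccc4cccnc34)[C@H](C(=O)Nc3cccc4cccnc34)C2 | intermediate (not isolated)
8 | (1R,2R,3R,4R)-3,4-bis[1-(dimethylsulfamoyl)-1H-imidazol-4-yl]-N1,N2-di(quinolin-8-yl)cyclobutane-1,2-dicarboxamide (amides trans, imidazoles trans, each imidazole cis to the adjacent amide) | CN(C)S(=O)(=O)n1cnc(c1)[C@H]2[C@@H](C(=O)Nc3cccc4cccnc34)[C@H](C(=O)Nc3cccc4cccnc34)[C@@H]2c1cn(S(=O)(=O)N(C)C)cn1 | intermediate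
9 | 1,1'-{(1R,2R,3R,4R)-3,4-bis[1-(dimethylsulfamoyl)-1H-imidazol-4-yl]cyclobutane-1,2-diyl}bis[N-(quinolin-8-yl)methanimine] | CN(C)S(=O)(=O)n1cnc(c1)[C@H]2[C@@H](C=Nc3cccc4cccnc34)[C@H](C=Nc3cccc4cccnc34)[C@@H]2c1cn(S(=O)(=O)N(C)C)cn1 | intermediate (not isolated)
10 | (1R,2R,3R,4R)-3,4-bis[1-(dimethylsulfamoyl)-1H-imidazol-4-yl]cyclobutane-1,2-dicarbaldehyde (each formyl cis to the adjacent imidazole) | CN(C)S(=O)(=O)n1cnc(c1)[C@H]2[C@@H](C=O)[C@H](C=O)[C@@H]2c1cn(S(=O)(=O)N(C)C)cn1 | intermediate (not isolated)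
11 | (1S,2S,3R,4R)-3,4-bis[1-(dimethylsulfamoyl)-1H-imidazol-4-yl]cyclobutane-1,2-dicarbaldehyde (all-trans) | CN(C)S(=O)(=O)n1cnc(c1)[C@H]2[C@H](C=O)[C@@H](C=O)[C@@H]2c1cn(S(=O)(=O)N(C)C)cn1 | intermediate
12 | (1R,2R,3S,4S)-1,2-bis[(dibenzylamino)methyl]-3,4-bis[1-(dimethylsulfamoyl)-1H-imidazol-4-yl]cyclobutane (all-trans) | CN(C)S(=O)(=O)n1cnc(c1)[C@H]2[C@H](CN(Cc3ccccc3)Cc3ccccc3)[C@@H](CN(Cc3ccccc3)Cc3ccccc3)[C@@H]2c1cn(S(=O)(=O)N(C)C)cn1 | intermediate
13 | 2,2'-dilithio derivative of 12 (lithium at C2 of each imidazole) | CN(C)S(=O)(=O)n1c([Li])nc(c1)[C@H]2[C@H](CN(Cc3ccccc3)Cc3ccccc3)[C@@H](CN(Cc3ccccc3)Cc3ccccc3)[C@@H]2c1cn(S(=O)(=O)N(C)C)c([Li])n1 | intermediate (not isolated)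
14 | (1R,2R,3S,4S)-1,2-bis[(dibenzylamino)methyl]-3,4-bis[2-azido-1-(dimethylsulfamoyl)-1H-imidazol-4-yl]cyclobutane | CN(C)S(=O)(=O)n1c(N=[N+]=[N-])nc(c1)[C@H]2[C@H](CN(Cc3ccccc3)Cc3ccccc3)[C@@H](CN(Cc3ccccc3)Cc3ccccc3)[C@@H]2c1cn(S(=O)(=O)N(C)C)c(N=[N+]=[N-])n1 | intermediate
15 | (1R,2R,3S,4S)-1,2-bis(aminomethyl)-3,4-bis[2-amino-1-(dimethylsulfamoyl)-1H-imidazol-4-yl]cyclobutane | CN(C)S(=O)(=O)n1c(N)nc(c1)[C@H]2[C@H](CN)[C@@H](CN)[C@@H]2c1cn(S(=O)(=O)N(C)C)c(N)n1 | intermediate
16 | (1R,2R,3S,4S)-1,2-bis(aminomethyl)-3,4-bis(2-amino-1H-imidazol-5-yl)cyclobutane | Nc1ncc([C@H]2[C@H](CN)[C@@H](CN)[C@@H]2c2cnc(N)[nH]2)[nH]1 | intermediate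
17 | 1-(4-bromo-1H-pyrrol-2-yl)-2,2,2-trichloroethanone | O=C(c1cc(Br)c[nH]1)C(Cl)(Cl)Cl | starting material
18 | N-{[(1R,2R,3S,4S)-2-(aminomethyl)-3,4-bis(2-amino-1H-imidazol-5-yl)cyclobutyl]methyl}-4-bromo-1H-pyrrole-2-carboxamide | Nc1ncc([C@H]2[C@H](CN)[C@@H](CNC(=O)c3cc(Br)c[nH]3)[C@@H]2c2cnc(N)[nH]2)[nH]1 | intermediate
19 | 2,2,2-trichloro-1-(1H-pyrrol-2-yl)ethanone | O=C(c1ccc[nH]1)C(Cl)(Cl)Cl | starting material
20 | desbromosceptrine | Nc1ncc([C@H]2[C@H](CNC(=O)c3ccc[nH]3)[C@@H](CNC(=O)c3cc(Br)c[nH]3)[C@@H]2c2cnc(N)[nH]2)[nH]1 | target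

**Step count**

Total: 10 steps. Longest linear sequence: 9 steps (steps 1 and 3 to 10; step 2 prepares the coupling partner 6).

**Steps most likely to fail, with fallbacks**

Step 3 (twofold C–H heteroarylation). The catalyst may be sequestered: the two deprotonated quinolinylamides of one substrate molecule can close a tetradentate N4 chelate around divalent palladium, and N3 of the iodoimidazole can bind palladium or silver, so turnover may stop before or after the first arylation. The fallback sets out from 1. Diacid chloride 3 is made as in step 1 and trapped with two equivalents of 2,3,5,6-tetrafluoro-4-(trifluoromethyl)aniline (pyridine, CH2Cl2) to give the bis(N-perfluoroaryl amide) F1, whose monodentate, weakly coordinating amidates cannot form the N4 trap. The known pyridine-ligand-assisted β-methylene arylation of such cycloalkanecarboxamides (Pd(OAc)2, 2-picoline, Ag2CO3, 6, 100 °C) should then give the 3,4-bis(imidazolyl) bisamide F2 with the same cis-to-amide sense. F2 is reduced with Cp2Zr(H)Cl to the bis(N-aryl aldimine) F3, which cold aqueous acid hydrolyses to 10; the route is rejoined at 10, and DBU gives 11.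

Step 4 (double amide reduction and epimerisation). Hydride transfer to the hindered, chelated zirconium amidates may stall on one arm, liberated aldehyde may be over-reduced, or material may be lost during imine hydrolysis before the epimerisation. The fallback sets out from 8. Boc2O and DMAP in MeCN give the twisted bis(N-Boc) imide F4. NaOMe in MeOH–THF cleaves both activated acyl groups and equilibrates the ester enolates, giving the all-trans dimethyl diester F5. LiBH4 in THF gives the all-trans diol F6, and Dess–Martin oxidation returns to the route at 11.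

Step 9 (mono-acylation of the C2-symmetric diamine). Nothing biases the first acylation over the second, so over-acylation to the bis(bromopyrrole) amide and some acylation of a free 2-aminoimidazole may erode the step. The fallback sets out from 15, where the only basic sites are the two alkylamines. One equivalent of HCl followed by one equivalent of Boc2O in MeOH (mono-ammonium protection of a symmetric diamine) gives the mono-carbamate F7; unreacted 15 is recovered and resubmitted. The free amine of F7 is acylated with 19 (i-Pr2NEt, DMF) to give the pyrrole amide carbamate F8. 2 M HCl in MeOH–H2O at 65 °C then removes the carbamate and both sulfamoyl groups to give the mono(pyrrole-2-carboxamide) amine F9, so only the unbrominated pyrrole amide sees acid. Acylation of F9 with 17 (i-Pr2NEt, DMF) rejoins the route at 20.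

**Further compounds**

F1 | step 3 | (1R,2R)-N1,N2-bis[2,3,5,6-tetrafluoro-4-(trifluoromethyl)phenyl]cyclobutane-1,2-dicarboxamide | C1[C@@H](C(=O)Nc2c(F)c(F)c(C(F)(F)F)c(F)c2F)[C@H](C(=O)Nc2c(F)c(F)c(C(F)(F)F)c(F)c2F)C1
F2 | step 3 | (1R,2R,3R,4R)-3,4-bis[1-(dimethylsulfamoyl)-1H-imidazol-4-yl]-N1,N2-bis[2,3,5,6-tetrafluoro-4-(trifluoromethyl)phenyl]cyclobutane-1,2-dicarboxamide | CN(C)S(=O)(=O)n1cnc(c1)[C@H]2[C@@H](C(=O)Nc3c(F)c(F)c(C(F)(F)F)c(F)c3F)[C@H](C(=O)Nc3c(F)c(F)c(C(F)(F)F)c(F)c3F)[C@@H]2c1cn(S(=O)(=O)N(C)C)cn1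
F3 | step 3 | bis{N-[2,3,5,6-tetrafluoro-4-(trifluoromethyl)phenyl]aldimine} of dialdehyde 10 (configuration of F2) | CN(C)S(=O)(=O)n1cnc(c1)[C@H]2[C@@H](C=Nc3c(F)c(F)c(C(F)(F)F)c(F)c3F)[C@H](C=Nc3c(F)c(F)c(C(F)(F)F)c(F)c3F)[C@@H]2c1cn(S(=O)(=O)N(C)C)cn1
F4 | step 4 | di-tert-butyl N,N'-{(1R,2R,3R,4R)-3,4-bis[1-(dimethylsulfamoyl)-1H-imidazol-4-yl]cyclobutane-1,2-dicarbonyl}bis[N-(quinolin-8-yl)carbamate] | CN(C)S(=O)(=O)n1cnc(c1)[C@H]2[C@@H](C(=O)N(C(=O)OC(C)(C)C)c3cccc4cccnc34)[C@H](C(=O)N(C(=O)OC(C)(C)C)c3cccc4cccnc34)[C@@H]2c1cn(S(=O)(=O)N(C)C)cn1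
F5 | step 4 | dimethyl (1S,2S,3R,4R)-3,4-bis[1-(dimethylsulfamoyl)-1H-imidazol-4-yl]cyclobutane-1,2-dicarboxylate (all-trans) | CN(C)S(=O)(=O)n1cnc(c1)[C@H]2[C@H](C(=O)OC)[C@@H](C(=O)OC)[C@@H]2c1cn(S(=O)(=O)N(C)C)cn1
F6 | step 4 | {(1S,2S,3R,4R)-3,4-bis[1-(dimethylsulfamoyl)-1H-imidazol-4-yl]cyclobutane-1,2-diyl}dimethanol (all-trans) | CN(C)S(=O)(=O)n1cnc(c1)[C@H]2[C@H](CO)[C@@H](CO)[C@@H]2c1cn(S(=O)(=O)N(C)C)cn1
F7 | step 9 | mono-N-Boc derivative of 15 (one CH2NHBoc, one CH2NH2, all-trans) | CN(C)S(=O)(=O)n1c(N)nc(c1)[C@H]2[C@H](CN)[C@@H](CNC(=O)OC(C)(C)C)[C@@H]2c1cn(S(=O)(=O)N(C)C)c(N)n1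
F8 | step 9 | N-Boc, N'-(1H-pyrrole-2-carbonyl) derivative of 15 (all-trans) | CN(C)S(=O)(=O)n1c(N)nc(c1)[C@H]2[C@H](CNC(=O)c3ccc[nH]3)[C@@H](CNC(=O)OC(C)(C)C)[C@@H]2c1cn(S(=O)(=O)N(C)C)c(N)n1
F9 | step 9 | N-{[(1R,2R,3S,4S)-2-(aminomethyl)-3,4-bis(2-amino-1H-imidazol-5-yl)cyclobutyl]methyl}-1H-pyrrole-2-carboxamide | Nc1ncc([C@H]2[C@H](CNC(=O)c3ccc[nH]3)[C@@H](CN)[C@@H]2c2cnc(N)[nH]2)[nH]1
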